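Two questions stand on this flask, and both ask where it stops.

| flask | G | L | remark | time |
|---|---|---|---|---|
| Saturday's | 7 mM | 10 mM | run made earlier |  |
| Wednesday's | 11 mM | 10 mM | run made earlier |  |
| flask | 5.0 mM | 10.0 mM |  | 5.0 min |

- Saturday's (time / min: G / %, X / %): 0.250: 34.7, 33.2; 0.500: 33.2, 31.5; 1.33: 33.8, 30.5; 3.00: 32.5, 29.9
- Wednesday's (time / min: G / %, X / %): 0.417: 45.3, 26.4; 1.00: 45.0, 25.3; 2.00: 43.8, 25.9; 3.00: 45.2, 24.6

(each reading ± 0.5 percentage points)

- share of the G used up at 5.0 min
- X at 5.0 min, in percent of the G charged

The nearest run is Saturday's, with the same L but more G, 7 mM against 5.0 mM. Its G reads 34.7 % at 0.250 min and still 32.5 % at 3.00 min, so Saturday's flask has almost stopped. Counting one L per G, its turnover at that last reading is 4.72 mM, with 2.27 mM of G and 5.28 mM of L left.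

Turnover over the product of those two amounts reads 0.394 mM⁻¹ on Saturday but 0.305 mM⁻¹ on Wednesday. Squaring the turnover, as for two products that both grow with it, gives 1.86 and 1.84, with mean 1.85. This reading is the plateau quotient, a reaction quotient under thermodynamic control: squared turnover over the product of the G and L left.

Held at that value, the flask reaches a turnover of 3.77 mM, or 75.4 % of its G, against Saturday's 67.5 %. Saturday's X holds 44.3 % of the G used, which puts X here at 33.4 %.

The forecast, reasoning that the G curve “looks like a fast equilibrium rather than a slow reaction”, says 72 % and 31.5 %, both lower than this reckoning.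

The flask gives 75.5 % and 34.3 %, both higher than the forecast's figures, by 3.5 percentage points and 2.8 points, which still counts as right within the tolerance.

    G + L ⇌ X + Z (K = 0.850, k = 59.0 M⁻¹ s⁻¹)
    X ⇌ E (K = 1.20, k = 0.0920 s⁻¹)

The half-life of the flask's slowest mode at the asked time is 0.0865 min, short against 5.0 min. X accordingly reads 34.3 % at 50.0 min, as at the asked time. The flask's 3.78 mM of Z marks a turnover whose quotient is 1.87. Another charge takes a flask off the forecast's 72 %: the reading 1.85, carried to 20 mM of G, gives 37.7 % used up, and that flask stands at 37.8 %.

All runs were computed for substances that don't exist, noise included.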